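**Retrosynthetic overview**

- Ring C of the terminal (lower) epicatechin unit is closed last by an oxa-[4+2] cycloaddition. The diene is an ortho-quinone methide on the terminal ring A, which already carries the two upper units at C8. The dienophile is the (Z)-enol gallate of 3,4-bis(benzyloxy)phenylacetaldehyde. The step forms O1–C2 and C3–C4 and brings in ring B, the third gallate and both stereocentres.
- Enabling feature: C4 of the terminal unit is an unsubstituted CH2 on C4a, ortho to C8a–O1 of a phloroglucinol-type ring A. This is an ortho-hydroxybenzyl (quinone methide) retron, and the cis C2-aryl/C3-acyloxy pair maps onto a Z-β-acyloxystyrene.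
- The quinone methide comes from a salicyl alcohol by loss of water, and the salicyl alcohol comes from a salicylaldehyde by reduction. The formyl group also deactivates the terminal arene during the second interflavan coupling.
- Both C4–C8 bonds come from Lewis-acid Friedel–Crafts couplings of one C4-activated, galloylated epicatechin electrophile: first with 3,5-bis(benzyloxy)phenol, then at C8 of the resulting unit.
- Ring order: the rings of the two upper units come intact from (−)-epicatechin; terminal ring A comes from the phenol and ring B from 3,4-bis(benzyloxy)benzaldehyde; terminal ring C is closed last; global hydrogenolysis follows.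

Key step: step 10

Assumption: the enantiomer of the binaphthyl phosphoric acid that gives the (2R,3R) unit is taken to be the one matched with the substrate; its facial sense is checked on a model.

**Step 1**
Reactants: 1 (−)-epicatechin
Product: 2 5,7,3',4'-tetra-O-benzyl-(−)-epicatechin
Conditions: BnBr (4.4 equiv), K2CO3, DMF, 0 °C to rt
Reagents that add atoms: benzyl bromide, BrCc1ccccc1
Why: Williamson etherification: under carbonate conditions only the four phenols are deprotonated, so the secondary 3-OH stays free and no stereocentre is touched.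

**Step 2**
Reactants: 2 5,7,3',4'-tetra-O-benzyl-(−)-epicatechin
Product: 3 4β-(2-ethoxyethoxy)-5,7,3',4'-tetra-O-benzylepicatechin (3,4-trans)
Conditions: DDQ (2 equiv), 2-ethoxyethanol (5 equiv), CH2Cl2, rt
Reagents that add atoms: 2-ethoxyethanol, CCOCCO
Why: Benzylic oxidative etherification: DDQ abstracts hydride from C4–H, which is activated by the 5,7-dioxygenated ring A, and the cation is captured by the alcohol on the face anti to the C3 oxygen, which should set the 4β (3,4-trans) centre.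

**Step 3**
Reactants: 3 4β-(2-ethoxyethoxy)-5,7,3',4'-tetra-O-benzylepicatechin; 4 3,4,5-tris(benzyloxy)benzoic acid
Product: 5 4β-(2-ethoxyethoxy)-5,7,3',4'-tetra-O-benzylepicatechin 3-O-[3,4,5-tris(benzyloxy)benzoate]
Conditions: DCC, DMAP (cat.), CH2Cl2, rt
Reagents that add atoms: none
Why: Steglich esterification of the hindered secondary alcohol by DMAP acyl transfer; the C4 benzylic ether is inert and no stereocentre changes.

**Step 4**
Reactants: 5 4β-(2-ethoxyethoxy)-5,7,3',4'-tetra-O-benzylepicatechin 3-O-[3,4,5-tris(benzyloxy)benzoate]; 6 3,5-bis(benzyloxy)phenol (3 equiv)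
Product: 7 4β-[2-hydroxy-4,6-bis(benzyloxy)phenyl]-5,7,3',4'-tetra-O-benzylepicatechin 3-O-[3,4,5-tris(benzyloxy)benzoate]
Conditions: TMSOTf (0.2 equiv), CH2Cl2, −78 to −40 °C; Et3N quench
Reagents that add atoms: none
Why: Lewis-acid Friedel–Crafts arylation at C4 of a 4-alkoxyflavan (the reaction type of interflavan coupling): ionisation gives the C4 cation, the 3-acyloxy group blocks the α face so that the arene should add 3,4-trans (4β), and the phenol should react at the less hindered carbon ortho to its free OH rather than at the carbon flanked by two benzyloxy groups.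

**Step 5**
Reactants: 7 4β-[2-hydroxy-4,6-bis(benzyloxy)phenyl]-5,7,3',4'-tetra-O-benzylepicatechin 3-O-[3,4,5-tris(benzyloxy)benzoate]
Product: 8 4β-[3-formyl-2-hydroxy-4,6-bis(benzyloxy)phenyl]-5,7,3',4'-tetra-O-benzylepicatechin 3-O-[3,4,5-tris(benzyloxy)benzoate]
Conditions: MgCl2 (3 equiv), Et3N (6 equiv), (CH2O)n (10 equiv), THF, 65 °C
Reagents that add atoms: paraformaldehyde (formaldehyde), C=O
Why: Casnati–Skattebøl ortho-formylation: the magnesium phenoxide delivers formaldehyde only to the one free carbon ortho to the phenol and the hydroxymethyl intermediate is oxidised in situ by a second formaldehyde, no stereocentre being involved.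

**Step 6**
Reactants: 8 4β-[3-formyl-2-hydroxy-4,6-bis(benzyloxy)phenyl]-5,7,3',4'-tetra-O-benzylepicatechin 3-O-[3,4,5-tris(benzyloxy)benzoate] (1.5 equiv, excess recovered); 5 4β-(2-ethoxyethoxy)-5,7,3',4'-tetra-O-benzylepicatechin 3-O-[3,4,5-tris(benzyloxy)benzoate]
Product: 9 [5,7,3',4'-tetra-O-benzyl-3-O-(tri-O-benzylgalloyl)epicatechin]-(4β→8)-[4β-(3-formyl-2-hydroxy-4,6-bis(benzyloxy)phenyl)-5,7,3',4'-tetra-O-benzyl-3-O-(tri-O-benzylgalloyl)epicatechin]
Conditions: TMSOTf (0.2 equiv), CH2Cl2, −78 to −30 °C; Et3N quench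
Reagents that add atoms: none
Why: Second Lewis-acid Friedel–Crafts interflavan coupling: the cation from 5 should attack C8 of the electron-rich ring A of 8 (the usual 4→8 preference) while the formyl-deactivated, hydrogen-bonded aryl ring stays inert, and the 3-acyloxy group again directs the new C4 centre to 4β.

**Step 7**
Reactants: 9 dimer salicylaldehyde from step 6
Product: 10 [5,7,3',4'-tetra-O-benzyl-3-O-(tri-O-benzylgalloyl)epicatechin]-(4β→8)-[4β-(3-hydroxymethyl-2-hydroxy-4,6-bis(benzyloxy)phenyl)-5,7,3',4'-tetra-O-benzyl-3-O-(tri-O-benzylgalloyl)epicatechin]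
Conditions: NaBH4, THF/MeOH (4:1), 0 °C; NaHCO3 work-up, used crude
Reagents that add atoms: none
Why: Chemoselective borohydride reduction of the aldehyde in the presence of the gallate (benzoate) esters and benzyl ethers; no stereocentre is formed.

**Step 8**
Reactants: 11 3,4-bis(benzyloxy)benzaldehyde
Product: 12 1,2-bis(benzyloxy)-4-ethynylbenzene
Conditions: dimethyl (1-diazo-2-oxopropyl)phosphonate, K2CO3, MeOH, rt
Reagents that add atoms: dimethyl (1-diazo-2-oxopropyl)phosphonate, COP(=O)(OC)C(=[N+]=[N-])C(C)=O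
Why: Seyferth–Gilbert homologation in the Bestmann–Ohira variant, which converts a non-enolisable aryl aldehyde into the terminal alkyne under mild carbonate conditions.

**Step 9**
Reactants: 12 1,2-bis(benzyloxy)-4-ethynylbenzene; 4 3,4,5-tris(benzyloxy)benzoic acid
Product: 13 (Z)-2-[3,4-bis(benzyloxy)phenyl]ethenyl 3,4,5-tris(benzyloxy)benzoate
Conditions: Ru(η3-CH2C(CH3)CH2)2(Ph2P(CH2)4PPh2) (2 mol%), toluene, 60 °C
Reagents that add atoms: none
Why: Ruthenium-catalysed anti-Markovnikov trans-addition of a carboxylic acid to a terminal aryl alkyne through a ruthenium vinylidene, which should give the (Z)-enol ester selectively.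

**Step 10**
Reactants: 10 dimer salicyl alcohol from step 7; 13 (Z)-2-[3,4-bis(benzyloxy)phenyl]ethenyl 3,4,5-tris(benzyloxy)benzoate (3 equiv)
Product: 15 henicosa-O-benzyl procyanidin C1 3,3',3''-tri-O-gallate (three 5,7,3',4'-tetra-O-benzyl-3-O-(tri-O-benzylgalloyl)epicatechin units linked 4β→8 twice; every unit 2R,3R), via ortho-quinone methide 14 (not isolated)
Conditions: 3,3'-bis(2,4,6-triisopropylphenyl)-1,1'-binaphthyl-2,2'-diyl hydrogen phosphate (10 mol%; enantiomer chosen for the (2R,3R) terminal unit of 15), 4 Å MS, toluene, 0 °C to rt, slow addition of 10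
Reagents that add atoms: none
Why: Proposed new method: the phosphoric acid ionises the 2,4,6-trioxygenated benzylic alcohol of 10 with loss of water (taken up by the molecular sieves) to ortho-quinone methide 14, held by hydrogen bonding to the chiral phosphate, and 14 is trapped by the electron-rich alkene of 13 in a concerted, asynchronous inverse-electron-demand oxa-[4+2] cycloaddition. The closest known reaction types are the chiral-phosphoric-acid-catalysed [4+2] cycloadditions of ortho-quinone methides generated from ortho-hydroxybenzyl alcohols with styrenes and vinyl sulfides, and the thermal cycloaddition of ortho-quinone methides with β-substituted styrenes to 2,3-disubstituted flavans; the new elements are a (Z)-enol ester of an arylacetaldehyde as the 2π partner and an unsubstituted methide on a chiral oligomer. Ring C of the terminal unit is closed in the [4+2] mode: C4–C3 bond formation leads (methide carbon onto the alkene carbon that bears the ester oxygen) and O1–C2 bond formation completes the six-membered ring. The cis relation of C2 and C3 follows from suprafacial addition to the Z alkene, and their absolute (2R,3R) sense is to be set by the face of 13 that the binaphthyl phosphate leaves open (reagent control), not by the remote centres of the dimer. The step needs regioselectivity, secured by the para-benzyloxy group on the aryl ring of 13, which stabilises developing positive charge at the future C2 far better than the acyloxy group does at C3; site selectivity of methide formation, secured by the single free phenol at C8a (the 5- and 7-oxygens are benzylated); and cycloaddition faster than Friedel–Crafts capture of 14, for which 13 is used in excess and 10 is added slowly.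

**Step 11**
Reactants: 15 henicosa-O-benzyl procyanidin C1 3,3',3''-tri-O-gallate
Product: 16 procyanidin C1 3,3',3''-tri-O-gallate
Conditions: H2 (1 atm), Pd(OH)2 on carbon, THF/MeOH/H2O, rt
Reagents that add atoms: none
Why: Heterogeneous hydrogenolysis of all twenty-one benzyl ethers under neutral conditions, which leaves the gallate esters, the benzylic C2–O1 bonds and the acid-labile interflavan bonds intact and touches no stereocentre.

**Compound list**

1 | (−)-epicatechin, (2R,3R) | O[C@@H]1Cc2c(O)cc(O)cc2O[C@@H]1c1ccc(O)c(O)c1 | starting material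

2 | 5,7,3',4'-tetra-O-benzyl-(−)-epicatechin | O[C@@H]1Cc2c(OCc5ccccc5)cc(OCc5ccccc5)cc2O[C@@H]1c1ccc(OCc5ccccc5)c(OCc5ccccc5)c1 | intermediate

3 | 4β-(2-ethoxyethoxy)-5,7,3',4'-tetra-O-benzylepicatechin | O[C@@H]1[C@@H](OCCOCC)c2c(OCc5ccccc5)cc(OCc5ccccc5)cc2O[C@@H]1c1ccc(OCc5ccccc5)c(OCc5ccccc5)c1 | intermediate

4 | 3,4,5-tris(benzyloxy)benzoic acid | OC(=O)c1cc(OCc2ccccc2)c(OCc2ccccc2)c(OCc2ccccc2)c1 | starting material

5 | 4β-(2-ethoxyethoxy)-5,7,3',4'-tetra-O-benzylepicatechin 3-O-[3,4,5-tris(benzyloxy)benzoate] | O=C(O[C@@H]1[C@@H](OCCOCC)c2c(OCc5ccccc5)cc(OCc5ccccc5)cc2O[C@@H]1c1ccc(OCc5ccccc5)c(OCc5ccccc5)c1)c1cc(OCc5ccccc5)c(OCc5ccccc5)c(OCc5ccccc5)c1 | intermediate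

6 | 3,5-bis(benzyloxy)phenol | Oc1cc(OCc2ccccc2)cc(OCc2ccccc2)c1 | starting material

7 | 4β-[2-hydroxy-4,6-bis(benzyloxy)phenyl]-5,7,3',4'-tetra-O-benzylepicatechin 3-O-[3,4,5-tris(benzyloxy)benzoate] | O=C(O[C@@H]1[C@@H](c2c(OCc5ccccc5)cc(OCc5ccccc5)cc2O)c2c(OCc5ccccc5)cc(OCc5ccccc5)cc2O[C@@H]1c1ccc(OCc5ccccc5)c(OCc5ccccc5)c1)c1cc(OCc5ccccc5)c(OCc5ccccc5)c(OCc5ccccc5)c1 | intermediate

8 | 4β-[3-formyl-2-hydroxy-4,6-bis(benzyloxy)phenyl]-5,7,3',4'-tetra-O-benzylepicatechin 3-O-[3,4,5-tris(benzyloxy)benzoate] | O=C(O[C@@H]1[C@@H](c2c(OCc5ccccc5)cc(OCc5ccccc5)c(C=O)c2O)c2c(OCc5ccccc5)cc(OCc5ccccc5)cc2O[C@@H]1c1ccc(OCc5ccccc5)c(OCc5ccccc5)c1)c1cc(OCc5ccccc5)c(OCc5ccccc5)c(OCc5ccccc5)c1 | intermediate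

9 | dimer salicylaldehyde: galloylated benzylated epicatechin-(4β→8)-[4β-(3-formyl-2-hydroxy-4,6-bis(benzyloxy)phenyl)] galloylated benzylated epicatechin | O=C(O[C@@H]1[C@@H](c2c(OCc5ccccc5)cc(OCc5ccccc5)c(C=O)c2O)c2c(OCc5ccccc5)cc(OCc5ccccc5)c([C@H]3c4c(OCc5ccccc5)cc(OCc5ccccc5)cc4O[C@H](c4ccc(OCc5ccccc5)c(OCc5ccccc5)c4)[C@@H]3OC(=O)c3cc(OCc5ccccc5)c(OCc5ccccc5)c(OCc5ccccc5)c3)c2O[C@@H]1c1ccc(OCc5ccccc5)c(OCc5ccccc5)c1)c1cc(OCc5ccccc5)c(OCc5ccccc5)c(OCc5ccccc5)c1 | intermediate

10 | dimer salicyl alcohol: as 9 with CH2OH in place of CHO | O=C(O[C@@H]1[C@@H](c2c(OCc5ccccc5)cc(OCc5ccccc5)c(CO)c2O)c2c(OCc5ccccc5)cc(OCc5ccccc5)c([C@H]3c4c(OCc5ccccc5)cc(OCc5ccccc5)cc4O[C@H](c4ccc(OCc5ccccc5)c(OCc5ccccc5)c4)[C@@H]3OC(=O)c3cc(OCc5ccccc5)c(OCc5ccccc5)c(OCc5ccccc5)c3)c2O[C@@H]1c1ccc(OCc5ccccc5)c(OCc5ccccc5)c1)c1cc(OCc5ccccc5)c(OCc5ccccc5)c(OCc5ccccc5)c1 | intermediate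

11 | 3,4-bis(benzyloxy)benzaldehyde | O=Cc1ccc(OCc2ccccc2)c(OCc2ccccc2)c1 | starting material

12 | 1,2-bis(benzyloxy)-4-ethynylbenzene | C#Cc1ccc(OCc2ccccc2)c(OCc2ccccc2)c1 | intermediate

13 | (Z)-2-[3,4-bis(benzyloxy)phenyl]ethenyl 3,4,5-tris(benzyloxy)benzoate | O=C(O/C=C\c1ccc(OCc2ccccc2)c(OCc2ccccc2)c1)c1cc(OCc2ccccc2)c(OCc2ccccc2)c(OCc2ccccc2)c1 | intermediate

14 | ortho-quinone methide of 10 (3,5-bis(benzyloxy)-6-methylidenecyclohexa-2,4-dienone carrying the dimer at C2) | O=C(O[C@@H]1[C@@H](C2=C(OCc5ccccc5)C=C(OCc5ccccc5)C(=C)C2=O)c2c(OCc5ccccc5)cc(OCc5ccccc5)c([C@H]3c4c(OCc5ccccc5)cc(OCc5ccccc5)cc4O[C@H](c4ccc(OCc5ccccc5)c(OCc5ccccc5)c4)[C@@H]3OC(=O)c3cc(OCc5ccccc5)c(OCc5ccccc5)c(OCc5ccccc5)c3)c2O[C@@H]1c1ccc(OCc5ccccc5)c(OCc5ccccc5)c1)c1cc(OCc5ccccc5)c(OCc5ccccc5)c(OCc5ccccc5)c1 | intermediate (not isolated)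

15 | henicosa-O-benzyl procyanidin C1 3,3',3''-tri-O-gallate | O=C(O[C@@H]1[C@@H](c2c(OCc5ccccc5)cc(OCc5ccccc5)c3c2O[C@H](c2ccc(OCc5ccccc5)c(OCc5ccccc5)c2)[C@H](OC(=O)c2cc(OCc5ccccc5)c(OCc5ccccc5)c(OCc5ccccc5)c2)C3)c2c(OCc5ccccc5)cc(OCc5ccccc5)c([C@H]3c4c(OCc5ccccc5)cc(OCc5ccccc5)cc4O[C@H](c4ccc(OCc5ccccc5)c(OCc5ccccc5)c4)[C@@H]3OC(=O)c3cc(OCc5ccccc5)c(OCc5ccccc5)c(OCc5ccccc5)c3)c2O[C@@H]1c1ccc(OCc5ccccc5)c(OCc5ccccc5)c1)c1cc(OCc5ccccc5)c(OCc5ccccc5)c(OCc5ccccc5)c1 | intermediate

16 | procyanidin C1 3,3',3''-tri-O-gallate | O=C(O[C@@H]1[C@@H](c2c(O)cc(O)c3c2O[C@H](c2ccc(O)c(O)c2)[C@H](OC(=O)c2cc(O)c(O)c(O)c2)C3)c2c(O)cc(O)c([C@H]3c4c(O)cc(O)cc4O[C@H](c4ccc(O)c(O)c4)[C@@H]3OC(=O)c3cc(O)c(O)c(O)c3)c2O[C@@H]1c1ccc(O)c(O)c1)c1cc(O)c(O)c(O)c1 | target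

**Step count and risks**

Total step count: 11. Longest linear sequence: 9 steps (steps 1, 2, 3, 4, 5, 6, 7, 10, 11); steps 8 and 9 form the dienophile branch.

Steps most likely to fail:

1. Step 10 (proposed new method). Facial selectivity may be poor if the chiral phosphate and the bulky chiral dimer are mismatched. The cis fidelity may erode if the addition turns stepwise through a benzylic cation at C2. The methide may be lost to Friedel–Crafts capture by the benzylated rings A. The enol ester may transfer its acyl group to the free phenol.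
 Fallback (known interflavan couplings, the terminal unit taken from epicatechin): setting out from 2, Steglich esterification with 4 (DCC, DMAP) gives 5,7,3',4'-tetra-O-benzylepicatechin 3-O-(tri-O-benzylgallate) F1. TMSOTf-catalysed coupling of electrophile 5 with an excess of F1 gives benzylated procyanidin B2 3,3'-di-O-gallate F2 (4β→8). A second TMSOTf coupling of 5 with F2, which reacts at C8 of its upper unit, comes back to the route at 15.

2. Step 6. The electrophile may self-condense through its own free C8, attack may be split between C8 and C6 of the nucleophile, and acid may scramble the existing C4–aryl bond.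
 Fallback (C8 blocking group instead of excess nucleophile): setting out from 5, bromination with N-bromosuccinimide (CH2Cl2, −40 °C) gives 8-bromo-4β-(2-ethoxyethoxy)-5,7,3',4'-tetra-O-benzylepicatechin 3-O-(tri-O-benzylgallate) F3, which cannot act as a nucleophile. Equimolar TMSOTf coupling of F3 with 8 gives the 8-bromo analogue of the dimer salicylaldehyde F4. Radical hydrodebromination (Bu3SnH, AIBN, toluene, 80 °C) comes back to the route at 9.

3. Step 5. Formylation of the hindered, electron-rich phenol may be sluggish, and the magnesium methoxide formed may transesterify the gallate.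
 Fallback (boron-templated hydroxymethylation, then oxidation): setting out from 7, phenylboronic acid, paraformaldehyde and catalytic propionic acid in toluene at reflux give the 2-phenyl-4H-1,3,2-benzodioxaborin of 7 F5. Oxidative cleavage of the boronate (H2O2, THF, 0 °C) gives 4β-[3-hydroxymethyl-2-hydroxy-4,6-bis(benzyloxy)phenyl]-5,7,3',4'-tetra-O-benzylepicatechin 3-O-(tri-O-benzylgallate) F6. MnO2 oxidation of the benzylic alcohol (CH2Cl2, rt) comes back to the route at 8.

**Further compounds**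

F1 | step 10 | 5,7,3',4'-tetra-O-benzylepicatechin 3-O-(tri-O-benzylgallate) | O=C(O[C@@H]1Cc2c(OCc5ccccc5)cc(OCc5ccccc5)cc2O[C@@H]1c1ccc(OCc5ccccc5)c(OCc5ccccc5)c1)c1cc(OCc5ccccc5)c(OCc5ccccc5)c(OCc5ccccc5)c1

F2 | step 10 | benzylated procyanidin B2 3,3'-di-O-gallate (4β→8) | O=C(O[C@@H]1Cc2c(OCc5ccccc5)cc(OCc5ccccc5)c([C@H]3c4c(OCc5ccccc5)cc(OCc5ccccc5)cc4O[C@H](c4ccc(OCc5ccccc5)c(OCc5ccccc5)c4)[C@@H]3OC(=O)c3cc(OCc5ccccc5)c(OCc5ccccc5)c(OCc5ccccc5)c3)c2O[C@@H]1c1ccc(OCc5ccccc5)c(OCc5ccccc5)c1)c1cc(OCc5ccccc5)c(OCc5ccccc5)c(OCc5ccccc5)c1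

F3 | step 6 | 8-bromo-4β-(2-ethoxyethoxy)-5,7,3',4'-tetra-O-benzylepicatechin 3-O-(tri-O-benzylgallate) | O=C(O[C@@H]1[C@@H](OCCOCC)c2c(OCc5ccccc5)cc(OCc5ccccc5)c(Br)c2O[C@@H]1c1ccc(OCc5ccccc5)c(OCc5ccccc5)c1)c1cc(OCc5ccccc5)c(OCc5ccccc5)c(OCc5ccccc5)c1

F4 | step 6 | 8-bromo analogue of 9 (bromine at C8 of the top unit) | O=C(O[C@@H]1[C@@H](c2c(OCc5ccccc5)cc(OCc5ccccc5)c(C=O)c2O)c2c(OCc5ccccc5)cc(OCc5ccccc5)c([C@H]3c4c(OCc5ccccc5)cc(OCc5ccccc5)c(Br)c4O[C@H](c4ccc(OCc5ccccc5)c(OCc5ccccc5)c4)[C@@H]3OC(=O)c3cc(OCc5ccccc5)c(OCc5ccccc5)c(OCc5ccccc5)c3)c2O[C@@H]1c1ccc(OCc5ccccc5)c(OCc5ccccc5)c1)c1cc(OCc5ccccc5)c(OCc5ccccc5)c(OCc5ccccc5)c1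

F5 | step 5 | 2-phenyl-4H-1,3,2-benzodioxaborin of 7 (boron bridging the phenol oxygen and the new ortho CH2O group) | O=C(O[C@@H]1[C@@H](c2c(OCc5ccccc5)cc(OCc5ccccc5)c3c2OB(c2ccccc2)OC3)c2c(OCc5ccccc5)cc(OCc5ccccc5)cc2O[C@@H]1c1ccc(OCc5ccccc5)c(OCc5ccccc5)c1)c1cc(OCc5ccccc5)c(OCc5ccccc5)c(OCc5ccccc5)c1

F6 | step 5 | 4β-[3-hydroxymethyl-2-hydroxy-4,6-bis(benzyloxy)phenyl]-5,7,3',4'-tetra-O-benzylepicatechin 3-O-(tri-O-benzylgallate) | O=C(O[C@@H]1[C@@H](c2c(OCc5ccccc5)cc(OCc5ccccc5)c(CO)c2O)c2c(OCc5ccccc5)cc(OCc5ccccc5)cc2O[C@@H]1c1ccc(OCc5ccccc5)c(OCc5ccccc5)c1)c1cc(OCc5ccccc5)c(OCc5ccccc5)c(OCc5ccccc5)c1
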